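The retrosynthesis first masks the three hydroxyls (3-O, 5-O, 3'-O) as acetates. It then cuts both side-chain C2''=C3'' double bonds, so the prenyl groups on C6 and C8 become allyl groups plus 2-methyl-2-butene.
Enabling feature: C6 and C8 of ring A carry the same ArCH2–CH=C(CH3)2 chain. Its olefin is isolated, has no E/Z element and is acid-sensitive beside the C5 hydroxyl. A CH2–CH=CH2 group survives acid, base and peroxide, and it can be delivered to exactly these two carbons from the flanking oxygens (the later O–C5 and O1).
Further cuts are O1–C2 and C3–O of ring C (oxidative chalcone cyclisation) and the chalcone Cα=Cβ bond (aldol condensation with the ring B aldehyde). The last cuts are the two aryl–CH2 bonds (double Claisen rearrangement) and the two O–allyl bonds.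
Forward: ring A is bought as an acetophenone and fully substituted first, ring B is joined as protected isovanillin, and ring C is the only ring formed. The MOM groups are then exchanged for acetates, the double metathesis follows, and mild methanolysis ends the route.
Stereochemistry: the target has no stereocentre and no configured double bond. The E-olefin of the chalcone and the two transient sp3 centres of ring C disappear when ring C aromatises.

Key step: step 9

Remark: flavone numbering is used (ring A = C5–C8, ring C = O1–C4, ring B primed, side chains doubly primed). Acetophenone and chalcone locants of ring A are primed. The four starting materials are assumed to be catalogue chemicals.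

Step 1
Reactants: 1 2',6'-dihydroxy-4'-methoxyacetophenone; 2 allyl bromide (3 equiv)
Product: 3 2',6'-bis(allyloxy)-4'-methoxyacetophenone
Conditions: K2CO3 (4 equiv), DMF, 65 °C
Reagents that add atoms: none
Why: Williamson ether synthesis (SN2 on allyl bromide), in which carbonate in a dipolar aprotic solvent favours O- over C-allylation of the phenoxides and warming with excess 2 also carries the second, carbonyl-chelated hydroxyl through.

Step 2
Reactants: 3 2',6'-bis(allyloxy)-4'-methoxyacetophenone
Product: 5 3',5'-diallyl-2',6'-dihydroxy-4'-methoxyacetophenone, via mono-rearranged phenol 4 (not isolated)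
Conditions: PhNEt2, 205 °C, argon, sealed tube
Reagents that add atoms: none
Why: Two consecutive aromatic Claisen rearrangements ([3,3] shift, then enolisation), in which each allyl group can settle only on a hydrogen-bearing ortho carbon (C3' or C5'), because a shift to the acetyl-bearing C1' cannot rearomatise and is relayed by a Cope shift to the same two carbons, so 5 is the only possible diallyl product.

Step 3
Reactants: 5 3',5'-diallyl-2',6'-dihydroxy-4'-methoxyacetophenone
Product: 6 3',5'-diallyl-2'-hydroxy-4'-methoxy-6'-(methoxymethoxy)acetophenone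
Conditions: MOMCl (1.2 equiv), K2CO3, acetone, rt → 45 °C
Reagents that add atoms: chloromethyl methyl ether (MOMCl), COCCl
Why: Selective phenol alkylation, since the two hydroxyls of 5 are equivalent and the one left after the first etherification is locked in a hydrogen bond to the acetyl oxygen and resists K2CO3/MOMCl, as known for phloroacetophenones; the mask prevents flavanone formation and removes the second phenoxide that would deactivate the ketone in steps 5 and 6.

Step 4
Reactants: 7 isovanillin (3-hydroxy-4-methoxybenzaldehyde)
Product: 8 4-methoxy-3-(methoxymethoxy)benzaldehyde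
Conditions: MOMCl, K2CO3, acetone, rt
Reagents that add atoms: chloromethyl methyl ether (MOMCl), COCCl
Why: Routine MOM protection of a phenol, which removes a phenoxide that would slow the aldol step and suffer under alkaline peroxide, and which is cleaved later together with the 5-O-MOM group.

Step 5
Reactants: 6 3',5'-diallyl-2'-hydroxy-4'-methoxy-6'-(methoxymethoxy)acetophenone; 8 4-methoxy-3-(methoxymethoxy)benzaldehyde
Product: 9 (E)-3',5'-diallyl-2'-hydroxy-4,4'-dimethoxy-3,6'-bis(methoxymethoxy)chalcone
Conditions: KOH (50 % aq.), EtOH, rt
Reagents that add atoms: none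
Why: Claisen–Schmidt condensation, in which the methyl ketone enolate of 6 adds to the non-enolisable aldehyde 8 and E1cB loss of water gives the thermodynamically preferred E-enone, while MOM ethers and allyl groups are inert to KOH at room temperature, where allyl-to-propenyl migration does not yet occur.

Step 6
Reactants: 9 (E)-3',5'-diallyl-2'-hydroxy-4,4'-dimethoxy-3,6'-bis(methoxymethoxy)chalcone
Product: 11 6,8-diallyl-3-hydroxy-7-methoxy-5-(methoxymethoxy)-2-[4-methoxy-3-(methoxymethoxy)phenyl]chromen-4-one, via trans-dihydroflavonol 10 (not isolated)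
Conditions: 30 % H2O2, NaOH (aq.), MeOH, 0 °C → rt
Reagents that add atoms: hydrogen peroxide, OO
Why: Algar–Flynn–Oyamada reaction, in which the 2'-phenoxide closes ring C on the β-carbon of the enone (6-endo), the α-carbon is hydroxylated to racemic trans-10 and further peroxide dehydrogenates C2–C3 so that both transient centres are erased; the sequence is precedented for 2'-hydroxychalcones bearing a 6'-OMOM group, the unactivated allyl olefins ignore the nucleophilic oxidant, and the MOM acetals are base-stable.

Step 7
Reactants: 11 6,8-diallyl-3-hydroxy-7-methoxy-5-(methoxymethoxy)-2-[4-methoxy-3-(methoxymethoxy)phenyl]chromen-4-one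
Product: 12 6,8-diallyl-3,5-dihydroxy-2-(3-hydroxy-4-methoxyphenyl)-7-methoxychromen-4-one
Conditions: HCl (3 M aq., cat.), MeOH, 55 °C
Reagents that add atoms: none
Why: Acid-catalysed transacetalisation of both aryl MOM ethers with methanol; a monosubstituted allyl olefin is not protonated by dilute HCl, so the neighbouring 5-OH cannot add to it, which is why the only acidic step is placed before the prenyl termini exist.

Step 8
Reactants: 12 6,8-diallyl-3,5-dihydroxy-2-(3-hydroxy-4-methoxyphenyl)-7-methoxychromen-4-one
Product: 13 6,8-diallyl-3,5-diacetoxy-2-(3-acetoxy-4-methoxyphenyl)-7-methoxychromen-4-one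
Conditions: Ac2O, pyridine, DMAP (cat.), rt → 45 °C
Reagents that add atoms: acetic anhydride, CC(=O)OC(C)=O
Why: DMAP-catalysed O-acylation of the enolic 3-OH and both phenols, the chelated and flanked 5-OH being the slowest and the reason for gentle warming.

Step 9
Reactants: 13 6,8-diallyl-3,5-diacetoxy-2-(3-acetoxy-4-methoxyphenyl)-7-methoxychromen-4-one; 14 2-methyl-2-butene (large excess, co-solvent)
Product: 17 3,5-diacetoxy-2-(3-acetoxy-4-methoxyphenyl)-7-methoxy-6,8-bis(3-methylbut-2-enyl)chromen-4-one, via 8-allyl-6-prenyl triacetate 15 (not isolated), via 6-allyl-8-prenyl triacetate 16 (not isolated)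
Conditions: second-generation Grubbs catalyst RuCl2(=CHPh)(PCy3)(H2IMes) (2 × 5 mol %), 1,4-benzoquinone (10 mol %), 14–CH2Cl2 1:1, gentle reflux (38–40 °C), argon
Reagents that add atoms: none
Why: Olefin cross-metathesis by the Chauvin mechanism: the 14-electron species left after PCy3 dissociation engages the unhindered CH=CH2 end of an allyl group, the resulting Ru=CH–CH2Ar alkylidene adds 14 to give a ruthenacyclobutane that cycloreverts to ArCH2–CH=C(CH3)2 and Ru=CHCH3, and this ethylidene picks up the next allyl terminus with release of propene, so that 13 passes through 15 and 16 to 17. The closest known reaction type is the cross-metathesis of allylarenes, o-allylphenol esters and C-allylflavonoids with 2-methyl-2-butene to give prenylarenes. Two C=C bonds (C2''=C3'' of each chain) are made, no ring is formed, and neither a stereocentre nor an E/Z element arises because each new olefin carbon bears two methyl groups. The step needs cross- over self-metathesis and freedom from allyl-to-propenyl migration: 14 as co-solvent outcompetes homodimerisation and re-opens any dimer, the trisubstituted product is too hindered to re-enter the cycle, propene leaves through the condenser, and 1,4-benzoquinone intercepts ruthenium hydrides. Ring-closing metathesis between the two allyl groups is no threat, since they stand meta on ring A with C7–OCH3 between them and could only give a strained bridged ring. The three acetates mask the 3-hydroxy-4-keto and 5-hydroxy-4-keto chelating sites, which keeps the ruthenium free and makes the flavonol soluble in CH2Cl2.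

Step 10
Reactants: 17 3,5-diacetoxy-2-(3-acetoxy-4-methoxyphenyl)-7-methoxy-6,8-bis(3-methylbut-2-enyl)chromen-4-one
Product: 18 3,5-dihydroxy-2-(3-hydroxy-4-methoxyphenyl)-7-methoxy-6,8-bis(3-methylbut-2-enyl)chromen-4-one (target)
Conditions: K2CO3 (3 equiv), MeOH–THF, 0 °C → rt, argon
Reagents that add atoms: none
Why: Base-mediated methanolysis (transesterification) of one enol acetate and two aryl acetates, which needs no acid, so the prenyl groups beside 5-OH cannot cyclise to chromans, while exclusion of air guards the flavonol anion against autoxidation.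

Compound list
1 | 2',6'-dihydroxy-4'-methoxyacetophenone | CC(=O)c1c(O)cc(OC)cc1O | starting material
2 | allyl bromide | C=CCBr | starting material
3 | 2',6'-bis(allyloxy)-4'-methoxyacetophenone | CC(=O)c1c(OCC=C)cc(OC)cc1OCC=C | intermediate
4 | 3'-allyl-6'-allyloxy-2'-hydroxy-4'-methoxyacetophenone (formed in situ) | CC(=O)c1c(O)c(CC=C)c(OC)cc1OCC=C | intermediate
5 | 3',5'-diallyl-2',6'-dihydroxy-4'-methoxyacetophenone | CC(=O)c1c(O)c(CC=C)c(OC)c(CC=C)c1O | intermediate
6 | 3',5'-diallyl-2'-hydroxy-4'-methoxy-6'-(methoxymethoxy)acetophenone | CC(=O)c1c(O)c(CC=C)c(OC)c(CC=C)c1OCOC | intermediate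
7 | isovanillin (3-hydroxy-4-methoxybenzaldehyde) | COc1ccc(C=O)cc1O | starting material
8 | 4-methoxy-3-(methoxymethoxy)benzaldehyde | COCOc1cc(C=O)ccc1OC | intermediate
9 | (E)-3',5'-diallyl-2'-hydroxy-4,4'-dimethoxy-3,6'-bis(methoxymethoxy)chalcone | COCOc1cc(/C=C/C(=O)c2c(O)c(CC=C)c(OC)c(CC=C)c2OCOC)ccc1OC | intermediate
10 | (±)-trans-6,8-diallyl-3-hydroxy-7-methoxy-5-(methoxymethoxy)-2-[4-methoxy-3-(methoxymethoxy)phenyl]chroman-4-one (formed in situ; racemic, 2R,3R enantiomer drawn) | COCOc1cc([C@H]2Oc3c(CC=C)c(OC)c(CC=C)c(OCOC)c3C(=O)[C@@H]2O)ccc1OC | intermediate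
11 | 6,8-diallyl-3-hydroxy-7-methoxy-5-(methoxymethoxy)-2-[4-methoxy-3-(methoxymethoxy)phenyl]chromen-4-one | COCOc1cc(-c2oc3c(CC=C)c(OC)c(CC=C)c(OCOC)c3c(=O)c2O)ccc1OC | intermediate
12 | 6,8-diallyl-3,5-dihydroxy-2-(3-hydroxy-4-methoxyphenyl)-7-methoxychromen-4-one | COc1ccc(-c2oc3c(CC=C)c(OC)c(CC=C)c(O)c3c(=O)c2O)cc1O | intermediate
13 | 6,8-diallyl-3,5-diacetoxy-2-(3-acetoxy-4-methoxyphenyl)-7-methoxychromen-4-one | COc1ccc(-c2oc3c(CC=C)c(OC)c(CC=C)c(OC(C)=O)c3c(=O)c2OC(C)=O)cc1OC(C)=O | intermediate
14 | 2-methyl-2-butene | CC=C(C)C | starting material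
15 | 8-allyl-3,5-diacetoxy-2-(3-acetoxy-4-methoxyphenyl)-7-methoxy-6-(3-methylbut-2-enyl)chromen-4-one (formed in situ) | COc1ccc(-c2oc3c(CC=C)c(OC)c(CC=C(C)C)c(OC(C)=O)c3c(=O)c2OC(C)=O)cc1OC(C)=O | intermediate
16 | 6-allyl-3,5-diacetoxy-2-(3-acetoxy-4-methoxyphenyl)-7-methoxy-8-(3-methylbut-2-enyl)chromen-4-one (formed in situ) | COc1ccc(-c2oc3c(CC=C(C)C)c(OC)c(CC=C)c(OC(C)=O)c3c(=O)c2OC(C)=O)cc1OC(C)=O | intermediate
17 | 3,5-diacetoxy-2-(3-acetoxy-4-methoxyphenyl)-7-methoxy-6,8-bis(3-methylbut-2-enyl)chromen-4-one | COc1ccc(-c2oc3c(CC=C(C)C)c(OC)c(CC=C(C)C)c(OC(C)=O)c3c(=O)c2OC(C)=O)cc1OC(C)=O | intermediate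
18 | 3,5-dihydroxy-2-(3-hydroxy-4-methoxyphenyl)-7-methoxy-6,8-bis(3-methylbut-2-enyl)chromen-4-one (CNP0261856.0) | COc1ccc(-c2oc3c(CC=C(C)C)c(OC)c(CC=C(C)C)c(O)c3c(=O)c2O)cc1O | target

Total step count: 10.
Longest linear sequence: 9 steps (steps 1, 2, 3, 5, 6, 7, 8, 9 and 10 from 1). Step 4 is a one-step branch from 7.

Steps most likely to fail

1. Step 6.
- Risk: the cyclisation may lose its regiocontrol. The 6'-substituent twists the carbonyl out of the plane of ring A. Epoxidation of the enone can then outrun the oxa-Michael closure, and attack of the phenoxide at Cα closes a five-membered ring instead of ring C.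
- Fallback: it sets out from 9 and returns at 12, so step 7 is skipped. Oxidation and ring closure are separated. The 2'-OH of 9 is capped (NaH, MOMCl, DMF, 0 °C) to give the tris-MOM chalcone F1. With no phenoxide present, Weitz–Scheffer epoxidation (30 % H2O2, NaOH, MeOH–THF) stops at the racemic trans-epoxy ketone F2. HCl in MeOH at 50 °C removes all three MOM groups. Either of the two equivalent ring A hydroxyls then opens the protonated epoxide at the benzylic carbon, whose cationic character is stabilised by the para-methoxy group of ring B. The six-membered ring therefore forms and gives the racemic trans-dihydroflavonol F3. Alkaline H2O2, which is known to dehydrogenate isolated dihydroflavonols, converts F3 into 12.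

2. Step 9.
- Risk: exchange may stall after one chain. Ruthenium hydrides may move the remaining allyl double bond into conjugation with ring A. The carbonyl-rich substrate may also slow the catalyst.
- Fallback: it sets out from 13 and returns at 17. The same C2''=C3'' bonds are built by carbonyl olefination. Lemieux–Johnson cleavage (OsO4 cat., NaIO4, 2,6-lutidine, dioxane–H2O) acts on both terminal olefins, which are far more accessible than the tetrasubstituted C2=C3 bond of ring C. It gives the bis(arylacetaldehyde) F4. A double Wittig reaction with isopropylidenetriphenylphosphorane (iPrPPh3I, n-BuLi, THF, −78 °C → 0 °C) then gives 17. Partial loss of acetate to the ylide is of no consequence, because step 10 removes these groups anyway.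

3. Step 2.
- Risk: at about 200 °C the second shift may remain incomplete. The o-allylphenols formed may add their hydroxyl across the olefin or decompose.
- Fallback: it sets out from 1 and returns at 5, replacing steps 1 and 2. The two aryl–CH2 bonds are formed by cross-coupling. Electrophilic iodination (NIS 2.2 equiv, TFA cat., MeCN, 0 °C → rt) at the two activated free positions gives 2',6'-dihydroxy-3',5'-diiodo-4'-methoxyacetophenone F5. A double Stille coupling with allyltributylstannane (Pd(PPh3)4, DMF, 90 °C), which tolerates free phenols and the ketone, gives 5.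

Further compounds
F1 | step 6 | (E)-3',5'-diallyl-4,4'-dimethoxy-2',3,6'-tris(methoxymethoxy)chalcone | COCOc1cc(/C=C/C(=O)c2c(OCOC)c(CC=C)c(OC)c(CC=C)c2OCOC)ccc1OC
F2 | step 6 | (±)-trans-[3,5-diallyl-4-methoxy-2,6-bis(methoxymethoxy)phenyl]{3-[4-methoxy-3-(methoxymethoxy)phenyl]oxiran-2-yl}methanone (racemic, αR,βS enantiomer drawn) | COCOc1cc([C@@H]2O[C@H]2C(=O)c3c(OCOC)c(CC=C)c(OC)c(CC=C)c3OCOC)ccc1OC
F3 | step 6 | (±)-trans-6,8-diallyl-3,5-dihydroxy-2-(3-hydroxy-4-methoxyphenyl)-7-methoxychroman-4-one (racemic, 2R,3R enantiomer drawn) | COc1ccc([C@H]2Oc3c(CC=C)c(OC)c(CC=C)c(O)c3C(=O)[C@@H]2O)cc1O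
F4 | step 9 | 2,2'-[3,5-diacetoxy-2-(3-acetoxy-4-methoxyphenyl)-7-methoxy-4-oxochromene-6,8-diyl]diacetaldehyde | COc1ccc(-c2oc3c(CC=O)c(OC)c(CC=O)c(OC(C)=O)c3c(=O)c2OC(C)=O)cc1OC(C)=O
F5 | step 2 | 2',6'-dihydroxy-3',5'-diiodo-4'-methoxyacetophenone | CC(=O)c1c(O)c(I)c(OC)c(I)c1O
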